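**Retrosynthetic overview**
- The target comes from its bis-silyl ether by desilylation, after an (E)-selective SeO2 oxidation of the terminal prenyl methyl group.
- Key disconnection: the ArCH2–CH2Ar' bond. The formyl carbon of a chromene-6-carbaldehyde is inverted into a benzyl-anion equivalent (tritylhydrazone azo anion) and alkylated by a 2,3-bis(silyloxy)benzyl bromide. Two normally electrophilic carbons are joined, N2 is lost, and the CH2–CH2 link forms without any hydrogenation.
- The chromene-6-carbaldehyde comes from ring-closing metathesis of an o-vinylaryl (S)-linalyl ether, itself made by SNAr of (S)-linalool alkoxide on 4-fluoro-3-vinylbenzaldehyde. The formyl group first activates the SNAr and then becomes the umpoled carbon.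
- The stereocentre is bought with (S)-linalool; its C–O bond is never broken, so (S)-linalool maps onto (S)-C2 of the target.
- Ring order: both benzene rings are bought; the pyran ring is the only ring made (step 3).

Assumption: (S)-(+)-linalool (coriandrol) of ≥98% ee and tritylhydrazine hydrochloride are taken as catalogue items.
Note: from step 3 on, everything is run at ≤40 °C and away from UV light, because 2H-chromenes can ring-open photochemically, which would racemise C2.

**Step 1**
Reactants: 1 3-bromo-4-fluorobenzaldehyde; 2 4,4,5,5-tetramethyl-2-vinyl-1,3,2-dioxaborolane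
Product: 3 4-fluoro-3-vinylbenzaldehyde
Conditions: PdCl2(dppf) (3 mol%), K2CO3, 1,4-dioxane/H2O 4:1, 80 °C
Reagents that add atoms: none
Why: Suzuki–Miyaura coupling at the C–Br bond, with the C–F bond and the aldehyde inert under these conditions and no stereocentre involved.

**Step 2**
Reactants: 3 4-fluoro-3-vinylbenzaldehyde; 4 (S)-(+)-linalool
Product: 6 4-{[(3S)-3,7-dimethylocta-1,6-dien-3-yl]oxy}-3-ethenylbenzaldehyde, via potassium (S)-linaloolate 5 (not isolated)
Conditions: 4 (1.2 equiv), KH (1.1 equiv), THF, 0 °C; then 3, DMF, 0 → 20 °C; Et3N-washed silica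
Reagents that add atoms: none
Why: Nucleophilic aromatic substitution (addition–elimination through a Meisenheimer adduct stabilised by the para-formyl group) in which the alkoxide oxygen attacks the arene, so the O–C bond at the stereocentre is untouched and (S) is retained; a tertiary alkoxide has no α-hydrogen and cannot reduce the aldehyde.

**Step 3**
Reactants: 6 4-{[(3S)-3,7-dimethylocta-1,6-dien-3-yl]oxy}-3-ethenylbenzaldehyde
Product: 7 (2S)-2-methyl-2-(4-methylpent-3-en-1-yl)-2H-chromene-6-carbaldehyde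
Conditions: second-generation Grubbs catalyst RuCl2(=CHPh)(PCy3)(H2IMes) (3 mol%), CH2Cl2 (0.01 M), 40 °C
Reagents that add atoms: none
Why: Ring-closing metathesis in which the catalyst loads on the unhindered styrene and closes the six-membered ring onto the linalyl vinyl group with loss of ethene, faster than the hindered vinyl group can start the competing cyclopentene closure onto the trisubstituted alkene; the stereocentre is not touched.

**Step 4**
Reactants: 7 (2S)-2-methyl-2-(4-methylpent-3-en-1-yl)-2H-chromene-6-carbaldehyde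
Product: 8 (2S)-2-methyl-2-(4-methylpent-3-en-1-yl)-2H-chromene-6-carbaldehyde (E)-N-tritylhydrazone
Conditions: TrNHNH2·HCl (1.1 equiv), NaOAc (1.2 equiv), EtOH/THF, 20 °C; crystallise
Reagents that add atoms: tritylhydrazine hydrochloride, Cl.NNC(c1ccccc1)(c1ccccc1)c1ccccc1
Why: Hydrazone condensation of an aromatic aldehyde, giving the (E)-hydrazone that carries the bulky N-trityl group needed to steer the next step to carbon.

**Step 5**
Reactants: 9 3-methylcatechol
Product: 10 2,3-bis(tert-butyldimethylsilyloxy)toluene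
Conditions: TBSCl (2.4 equiv), imidazole (5 equiv), DMF, 20 °C
Reagents that add atoms: tert-butyldimethylsilyl chloride, CC(C)(C)[Si](C)(C)Cl
Why: Standard imidazole-promoted silylation of both phenols, chosen because aryl silyl ethers survive amide base and radical conditions and come off with fluoride at the end.

**Step 6**
Reactants: 10 2,3-bis(tert-butyldimethylsilyloxy)toluene
Product: 11 2,3-bis(tert-butyldimethylsilyloxy)benzyl bromide
Conditions: NBS (1.05 equiv), AIBN (5 mol%), PhCF3, 80 °C
Reagents that add atoms: N-bromosuccinimide, O=C1CCC(=O)N1Br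
Why: Wohl–Ziegler radical benzylic bromination, run in a non-polar solvent with an initiator so that the radical chain at the methyl group outruns ionic ring bromination.

**Step 7 (key step)**
Reactants: 8 (2S)-2-methyl-2-(4-methylpent-3-en-1-yl)-2H-chromene-6-carbaldehyde (E)-N-tritylhydrazone; 11 2,3-bis(tert-butyldimethylsilyloxy)benzyl bromide
Product: 14 (2S)-6-{2-[2,3-bis(tert-butyldimethylsilyloxy)phenyl]ethyl}-2-methyl-2-(4-methylpent-3-en-1-yl)-2H-chromene, via lithium azo anion 12 (not isolated), via trityl azo compound 13 (not isolated)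
Conditions: LiN(iPr)2 (0.98 equiv), THF, −78 °C; 11 (1.2 equiv), −78 → −20 °C; then EtSH (15 equiv), 0 → 25 °C, dark
Reagents that add atoms: none
Why: Baldwin-type reductive alkylation of a tritylhydrazone azo anion, in which the N-lithiated hydrazone is an aza-allyl anion whose nitrogen is shielded by trityl, so the former aldehyde carbon acts as a benzyl anion toward the benzylic bromide; the resulting trityl azo compound loses N2 by homolysis near room temperature and the benzylic radical takes hydrogen from the thiol, the trityl radical capping the thiyl radical; the epimeric centre in 13 disappears and C2 is untouched.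

**Step 8**
Reactants: 14 (2S)-6-{2-[2,3-bis(tert-butyldimethylsilyloxy)phenyl]ethyl}-2-methyl-2-(4-methylpent-3-en-1-yl)-2H-chromene
Product: 15 (2E)-5-[(2S)-6-{2-[2,3-bis(tert-butyldimethylsilyloxy)phenyl]ethyl}-2-methyl-2H-chromen-2-yl]-2-methylpent-2-en-1-ol
Conditions: SeO2 (0.5 equiv), t-BuOOH (3 equiv), salicylic acid (0.1 equiv), CH2Cl2, 0 → 20 °C; stop near 70% conversion and recycle 14
Reagents that add atoms: selenium dioxide, O=[Se]=O; tert-butyl hydroperoxide, CC(C)(C)OO
Why: SeO2/t-BuOOH allylic oxidation (ene reaction then [2,3]-sigmatropic shift) attacks the E-methyl of the gem-dimethyl alkene and so fixes the (E)-allylic alcohol, while the chromene alkene has no allylic C–H and the stereocentre is not involved.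

**Step 9**
Reactants: 15 (2E)-5-[(2S)-6-{2-[2,3-bis(tert-butyldimethylsilyloxy)phenyl]ethyl}-2-methyl-2H-chromen-2-yl]-2-methylpent-2-en-1-ol
Product: 16 3-(2-{(2S)-2-[(3E)-5-hydroxy-4-methylpent-3-en-1-yl]-2-methyl-2H-chromen-6-yl}ethyl)benzene-1,2-diol (CNP0267525.1)
Conditions: Bu4NF (2.2 equiv), AcOH (2.5 equiv), degassed THF, 0 °C, argon
Reagents that add atoms: none
Why: Fluoride-mediated cleavage of the two aryl silyl ethers, buffered with acetic acid so the air-sensitive catechol is never present as its dianion and nothing else in the molecule reacts.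

**Compound list**
1 | 3-bromo-4-fluorobenzaldehyde | O=Cc1ccc(F)c(Br)c1 | starting material
2 | 4,4,5,5-tetramethyl-2-vinyl-1,3,2-dioxaborolane | C=CB1OC(C)(C)C(C)(C)O1 | starting material
3 | 4-fluoro-3-vinylbenzaldehyde | O=Cc1ccc(F)c(C=C)c1 | intermediate
4 | (S)-(+)-linalool, (3S)-3,7-dimethylocta-1,6-dien-3-ol | CC(C)=CCC[C@](C)(O)C=C | starting material
5 | potassium (3S)-3,7-dimethylocta-1,6-dien-3-olate | [K+].CC(C)=CCC[C@](C)([O-])C=C | intermediate
6 | 4-{[(3S)-3,7-dimethylocta-1,6-dien-3-yl]oxy}-3-ethenylbenzaldehyde | CC(C)=CCC[C@](C)(Oc1ccc(C=O)cc1C=C)C=C | intermediate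
7 | (2S)-2-methyl-2-(4-methylpent-3-en-1-yl)-2H-chromene-6-carbaldehyde | CC(C)=CCC[C@@]1(C)C=Cc2cc(C=O)ccc2O1 | intermediate
8 | (2S)-2-methyl-2-(4-methylpent-3-en-1-yl)-2H-chromene-6-carbaldehyde (E)-N-tritylhydrazone | CC(C)=CCC[C@@]1(C)C=Cc2cc(/C=N/NC(c3ccccc3)(c4ccccc4)c5ccccc5)ccc2O1 | intermediate
9 | 3-methylcatechol (3-methylbenzene-1,2-diol) | Cc1cccc(O)c1O | starting material
10 | 2,3-bis(tert-butyldimethylsilyloxy)toluene | Cc1cccc(O[Si](C)(C)C(C)(C)C)c1O[Si](C)(C)C(C)(C)C | intermediate
11 | 2,3-bis(tert-butyldimethylsilyloxy)benzyl bromide | BrCc1cccc(O[Si](C)(C)C(C)(C)C)c1O[Si](C)(C)C(C)(C)C | intermediate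
12 | lithium azo anion of 8 (N-lithio tritylhydrazone) | [Li+].CC(C)=CCC[C@@]1(C)C=Cc2cc(/C=N/[N-]C(c3ccccc3)(c4ccccc4)c5ccccc5)ccc2O1 | intermediate
13 | (2S)-6-{2-[2,3-bis(tert-butyldimethylsilyloxy)phenyl]-1-[(E)-trityldiazenyl]ethyl}-2-methyl-2-(4-methylpent-3-en-1-yl)-2H-chromene, both epimers at the diazenyl carbon | CC(C)=CCC[C@@]1(C)C=Cc2cc(C(Cc3cccc(O[Si](C)(C)C(C)(C)C)c3O[Si](C)(C)C(C)(C)C)/N=N/C(c4ccccc4)(c5ccccc5)c6ccccc6)ccc2O1 | intermediate
14 | (2S)-6-{2-[2,3-bis(tert-butyldimethylsilyloxy)phenyl]ethyl}-2-methyl-2-(4-methylpent-3-en-1-yl)-2H-chromene | CC(C)=CCC[C@@]1(C)C=Cc2cc(CCc3cccc(O[Si](C)(C)C(C)(C)C)c3O[Si](C)(C)C(C)(C)C)ccc2O1 | intermediate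
15 | (2E)-5-[(2S)-6-{2-[2,3-bis(tert-butyldimethylsilyloxy)phenyl]ethyl}-2-methyl-2H-chromen-2-yl]-2-methylpent-2-en-1-ol | C/C(=C\CC[C@@]1(C)C=Cc2cc(CCc3cccc(O[Si](C)(C)C(C)(C)C)c3O[Si](C)(C)C(C)(C)C)ccc2O1)CO | intermediate
16 | 3-(2-{(2S)-2-[(3E)-5-hydroxy-4-methylpent-3-en-1-yl]-2-methyl-2H-chromen-6-yl}ethyl)benzene-1,2-diol | C/C(=C\CC[C@@]1(C)C=Cc2cc(CCc3cccc(O)c3O)ccc2O1)CO | target

**Step count and risks**
Total steps: 9. Longest linear sequence: 7 (steps 1, 2, 3, 4, 7, 8, 9 from compound 1).

Most likely to fail, step 7 (the azo-anion alkylation and nitrogen loss). The anion could alkylate on nitrogen, the azo compound 13 could tautomerise to a hydrazone under residual base, or the benzylic radical could recombine with trityl instead of taking hydrogen. The fallback sets out from 7 and comes back at 14 by making the same bond from the other side with a B-alkyl Suzuki–Miyaura coupling. Methylenation of 7 (Ph3P=CH2 from Ph3PCH3Br and KOtBu, THF, 0 °C) gives (2S)-6-ethenyl-2-methyl-2-(4-methylpent-3-en-1-yl)-2H-chromene F3. 9-BBN-H (1.1 equiv, THF, 0 → 20 °C) hydroborates only the terminal vinyl group to give 9-{2-[(2S)-2-methyl-2-(4-methylpent-3-en-1-yl)-2H-chromen-6-yl]ethyl}-9-borabicyclo[3.3.1]nonane F4. This is coupled in the same flask (PdCl2(dppf), aqueous K3PO4, THF/DMF, 45 °C) with 1-bromo-2,3-bis(tert-butyldimethylsilyloxy)benzene F5, made from 3-bromocatechol, TBSCl and imidazole, to give 14.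

Second, step 2 (SNAr of a hindered tertiary alkoxide next to a vinyl group). The reaction may be slow, and the product ether 6 can ionise or undergo Claisen rearrangement if heated or acidified. The fallback sets out from 1 and 4 and comes back at 7, closing the pyran ring through the C–O bond last. Jeffery–Heck arylation of 4 with 1 (Pd(OAc)2, Bu4NCl, NaHCO3, DMF, 80 °C) gives 4-fluoro-3-[(1E,3S)-3-hydroxy-3,7-dimethylocta-1,6-dien-1-yl]benzaldehyde F1. Triplet-sensitised E-to-Z isomerisation (Ir(ppy)3 1 mol%, blue LED, MeCN, 20 °C) gives 4-fluoro-3-[(1Z,3S)-3-hydroxy-3,7-dimethylocta-1,6-dien-1-yl]benzaldehyde F2. Its tertiary alkoxide (KN(SiMe3)2, DMF, 0 → 20 °C) then displaces the para-formyl-activated fluoride intramolecularly to give 7, again without touching the C–O bond of the stereocentre.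

Third, step 8 (late SeO2 oxidation). Conversion is usually incomplete, over-oxidation to the enal competes, and the substrate is precious. The fallback sets out from 14 and comes back at 15, exchanging the alkene terminus instead of oxidising a C–H bond. Cross-metathesis of 14 with methacrolein (10 equiv, second-generation Hoveyda–Grubbs catalyst RuCl2(=CH-C6H4-2-OiPr)(H2IMes) 5 mol%, CH2Cl2, 40 °C) gives (2E)-5-[(2S)-6-{2-[2,3-bis(tert-butyldimethylsilyloxy)phenyl]ethyl}-2-methyl-2H-chromen-2-yl]-2-methylpent-2-enal F6. Luche reduction (NaBH4, CeCl3·7H2O, MeOH, 0 °C) then gives 15. Any F6 formed by over-oxidation in step 8 itself is returned to 15 the same way.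

**Further compounds**
F1 | step 2 | 4-fluoro-3-[(1E,3S)-3-hydroxy-3,7-dimethylocta-1,6-dien-1-yl]benzaldehyde | CC(C)=CCC[C@](C)(O)/C=C/c1cc(C=O)ccc1F
F2 | step 2 | 4-fluoro-3-[(1Z,3S)-3-hydroxy-3,7-dimethylocta-1,6-dien-1-yl]benzaldehyde | CC(C)=CCC[C@](C)(O)/C=C\c1cc(C=O)ccc1F
F3 | step 7 | (2S)-6-ethenyl-2-methyl-2-(4-methylpent-3-en-1-yl)-2H-chromene | CC(C)=CCC[C@@]1(C)C=Cc2cc(C=C)ccc2O1
F4 | step 7 | 9-{2-[(2S)-2-methyl-2-(4-methylpent-3-en-1-yl)-2H-chromen-6-yl]ethyl}-9-borabicyclo[3.3.1]nonane | CC(C)=CCC[C@@]1(C)C=Cc2cc(CCB3C4CCCC3CCC4)ccc2O1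
F5 | step 7 | 1-bromo-2,3-bis(tert-butyldimethylsilyloxy)benzene | Brc1cccc(O[Si](C)(C)C(C)(C)C)c1O[Si](C)(C)C(C)(C)C
F6 | step 8 | (2E)-5-[(2S)-6-{2-[2,3-bis(tert-butyldimethylsilyloxy)phenyl]ethyl}-2-methyl-2H-chromen-2-yl]-2-methylpent-2-enal | C/C(=C\CC[C@@]1(C)C=Cc2cc(CCc3cccc(O[Si](C)(C)C(C)(C)C)c3O[Si](C)(C)C(C)(C)C)ccc2O1)C=O
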